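**Plan**
- Retrosynthesis: the enyne C(sp)–C(sp2) bond is cut first (oxolanyl alkyne plus a bromo-iodo-triene). The alkyne carbon and the ester arm are then cut back to a C2-symmetric oxolane-2,5-dimethanol. In the ring, the two C–C bonds C2–C3 and C4–C5 are cut together.
- Enabling feature: in the oxolane, O1 is flanked by two CH(O) carbons, C2 and C5, joined by an unsubstituted C3–C4 ethano unit, and the 2,5-substituents are trans. The ring core therefore has a local C2 axis through O1 and the C3–C4 midpoint. An oxydiacetyl unit maps onto C2–O1–C5; two identical acyl groups make both α-oxy carbons nucleophilic (polarity reversal of the dissonant 1,4-dioxygen pattern) toward a two-carbon bis-electrophile.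
- Forward: the oxydiacetyl bis-imide is assembled from diglycolic anhydride by two successive N-acylations. The ring is then made (both C–C bonds in one flask) and the acyl helpers are reduced off. The homotopic arms are told apart by mono-iodination, followed by radical chain extension, oxidation and alkyne homologation. The side chain is built separately and joined last.
- Stereochemistry: both ring centres come from two (R)-4-benzyloxazolidinone auxiliaries in the ring-forming step (same sense at C2 and C5 means trans). The E-iodoalkene comes from hydrozirconation; the Z,Z-bromodiene from (Z)-3-bromoacrylate and a Z-selective Wittig reaction.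

Key step: step 3

Remark: ring numbering is O1, C2 (butanoate arm), C3, C4, C5 (alkynyl chain). The target is the 2,5-trans oxolane; its (2R,5S) label only reflects the different CIP ranking at the two carbons.

Step 1
Reactants: 1 (R)-4-benzyloxazolidin-2-one; 2 1,4-dioxane-2,6-dione (diglycolic anhydride)
Product: 4 2-{2-[(R)-4-benzyl-2-oxooxazolidin-3-yl]-2-oxoethoxy}acetic acid, via lithium oxazolidinide 3 (not isolated)
Conditions: n-BuLi (1.0 equiv), THF, −78 °C; then 2 (1.05 equiv), −78 to 0 °C; aqueous HCl work-up
Reagents that add atoms: none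
Why: Ring opening of a cyclic anhydride by a lithiated oxazolidinone (nucleophilic acyl substitution) is a standard N-acylation; the two anhydride carbonyls are equivalent, the lithium carboxylate formed is inert to a second attack, and the auxiliary stereocentre is untouched.

Step 2
Reactants: 4 2-{2-[(R)-4-benzyl-2-oxooxazolidin-3-yl]-2-oxoethoxy}acetic acid; 1 (R)-4-benzyloxazolidin-2-one
Product: 6 (4R,4'R)-3,3'-(2,2'-oxydiacetyl)bis(4-benzyloxazolidin-2-one), via mixed pivalic anhydride 5 (not isolated)
Conditions: pivaloyl chloride (1.05 equiv), Et3N (2.5 equiv), THF, −20 °C; then LiCl, 1 (1.0 equiv), −20 °C to rt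
Reagents that add atoms: none
Why: N-acylation of an oxazolidinone by a mixed pivalic anhydride under LiCl/Et3N activation, in which the nucleophile attacks the less hindered glycolyl carbonyl of 5 and not the pivaloyl carbonyl, while the mild amine base leaves the imide already present alone.

Step 3
Reactants: 6 (4R,4'R)-3,3'-(2,2'-oxydiacetyl)bis(4-benzyloxazolidin-2-one); 7 ethane-1,2-diyl bis(trifluoromethanesulfonate)
Product: 10 (4R,4'R)-3,3'-[(2S,5S)-oxolane-2,5-dicarbonyl]bis(4-benzyloxazolidin-2-one), via disodium bis-enolate 8 (not isolated), via mono-alkylated sodium enolate 9 (not isolated)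
Conditions: NaN(SiMe3)2 (2.1 equiv), THF, −78 °C; then 7 (1.0 equiv), high dilution, −78 to −40 °C; AcOH quench
Reagents that add atoms: none
Why: Proposed new method: double deprotonation gives the bis-(Z)-sodium enolate 8, one enolate carbon of which displaces a primary triflate of 7 in an intermolecular SN2 step to give 9, whereupon the second enolate carbon displaces the remaining triflate intramolecularly, so that both ring C–C bonds (C2–C3 and C4–C5) are made in one flask from an ether whose oxygen is already in place. The closest known reaction types are the auxiliary-controlled alkylation of sodium enolates of N-(alkoxyacetyl)oxazolidinones (Evans alkylation of glycolate imides) and the cycloalkylation of dianions of chiral succinate diesters with α,ω-dielectrophiles; new is their union on an oxygen-bridged bis-enolate with a two-carbon bis-electrophile. The oxolane closes in a 5-exo-tet mode with the enolate double bond exocyclic to the forming ring, which is geometrically favourable. Each new stereocentre is controlled by its own (R)-4-benzyloxazolidinone through the sodium-chelated (Z)-enolate, the electrophilic carbon approaching anti to the benzyl group, which should give S at both α-carbons; because both centres are set with the same sense the product is the C2-symmetric 2,5-trans isomer, the cis isomer requiring one mismatched alkylation. The step needs C- over O-alkylation (chelated sodium enolates, SN2 at a primary carbon), ring closure over a second intermolecular alkylation (intramolecular second step, one equivalent of 7, dilution) and substitution over elimination from 7 (low temperature, weakly basic imide enolates).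

Step 4
Reactants: 10 (4R,4'R)-3,3'-[(2S,5S)-oxolane-2,5-dicarbonyl]bis(4-benzyloxazolidin-2-one)
Product: 11 [(2S,5S)-oxolane-2,5-diyl]dimethanol
Conditions: LiBH4, MeOH (2 equiv), THF, 0 °C
Reagents that add atoms: none
Why: Reductive cleavage of an N-acyloxazolidinone, in which LiBH4 attacks the exocyclic imide carbonyl and reduces it to the primary alcohol with release of the auxiliary, without enolization of the α-alkoxy centres.

Step 5
Reactants: 11 [(2S,5S)-oxolane-2,5-diyl]dimethanol
Product: 12 [(2S,5S)-5-(iodomethyl)oxolan-2-yl]methanol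
Conditions: PPh3 (0.9 equiv), I2 (0.9 equiv), imidazole, THF/MeCN, 0 °C
Reagents that add atoms: iodine, II
Why: An Appel-type iodination (alkoxyphosphonium iodide, then SN2 by iodide at the primary carbon) converts one hydroxyl into the iodide, and because the two hydroxymethyl groups are homotopic through the C2 axis only one mono-iodide can form, so a deficit of reagent should give it together with recoverable diol.

Step 6
Reactants: 12 [(2S,5S)-5-(iodomethyl)oxolan-2-yl]methanol; 13 methyl acrylate
Product: 14 methyl 4-[(2R,5S)-5-(hydroxymethyl)oxolan-2-yl]butanoate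
Conditions: Bu3SnH (slow addition), AIBN (cat.), 13 (excess), benzene, 80 °C
Reagents that add atoms: none
Why: Giese reaction, in which the nucleophilic primary alkyl radical from the C–I bond adds to the β-carbon of the electron-poor acrylate faster than it is reduced when the stannane is kept dilute, the β-oxygen radical does not open the ring, and the free hydroxyl and both ring stereocentres are untouched.

Step 7
Reactants: 14 methyl 4-[(2R,5S)-5-(hydroxymethyl)oxolan-2-yl]butanoate
Product: 15 methyl 4-[(2R,5S)-5-formyloxolan-2-yl]butanoate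
Conditions: Dess–Martin periodinane, CH2Cl2, 0 °C to rt; used crude
Reagents that add atoms: none
Why: Dess–Martin oxidation takes the primary alcohol to the aldehyde under near-neutral, non-enolizing conditions, so the ester survives and the α-alkoxy stereocentre should not epimerize.

Step 8
Reactants: 15 methyl 4-[(2R,5S)-5-formyloxolan-2-yl]butanoate
Product: 16 methyl 4-[(2R,5S)-5-ethynyloxolan-2-yl]butanoate
Conditions: dimethyl (1-diazo-2-oxopropyl)phosphonate, K2CO3, MeOH, 0 °C to rt
Reagents that add atoms: dimethyl (1-diazo-2-oxopropyl)phosphonate, COP(=O)(OC)C(=[N+]=[N-])C(C)=O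
Why: Ohira–Bestmann modification of the Seyferth–Gilbert homologation, in which the diazomethylphosphonate anion converts the aldehyde through a diazoalkene and 1,2-hydrogen shift into the terminal alkyne, while in methanol the methyl ester can only exchange with itself and the mild carbonate base at 0 °C should leave the α-alkoxy centre intact.

Step 9
Reactants: 17 hept-6-yn-1-ol
Product: 18 7-bromohept-1-yne
Conditions: CBr4, PPh3, CH2Cl2, 0 °C
Reagents that add atoms: tetrabromomethane, BrC(Br)(Br)Br
Why: Appel bromination of a primary alcohol (SN2 by bromide on the alkoxyphosphonium ion), to which the terminal alkyne is inert.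

Step 10
Reactants: 18 7-bromohept-1-yne
Product: 20 (E)-7-bromo-1-iodohept-1-ene, via alkenylzirconocene chloride 19 (not isolated)
Conditions: Cp2Zr(H)Cl, THF, rt; then I2, 0 °C
Reagents that add atoms: iodine, II
Why: Hydrozirconation adds Zr–H syn across the terminal alkyne with zirconium at the terminal carbon and iodinolysis of the C–Zr bond proceeds with retention, which gives the (E)-1-iodoalkene, the primary bromide being tolerated at room temperature.

Step 11
Reactants: 20 (E)-7-bromo-1-iodohept-1-ene
Product: 21 [(E)-7-iodohept-6-en-1-yl]triphenylphosphonium bromide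
Conditions: PPh3, MeCN, 80 °C
Reagents that add atoms: triphenylphosphine, c1ccc(cc1)P(c1ccccc1)c1ccccc1
Why: SN2 quaternization of PPh3 by the primary alkyl bromide, whereas an alkenyl iodide does not react with PPh3 in the absence of a transition metal.

Step 12
Reactants: 22 ethyl (Z)-3-bromoprop-2-enoate
Product: 24 (Z)-3-bromoprop-2-enal, via aluminium hemiacetal 23 (not isolated)
Conditions: i-Bu2AlH (1.05 equiv), CH2Cl2, −78 °C; MeOH, then aqueous sodium potassium tartrate, 0 °C; dried cold solution used at once
Reagents that add atoms: none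
Why: Partial reduction of an ester, in which i-Bu2AlH adds once at −78 °C and the tetrahedral aluminium hemiacetal 23 persists until hydrolytic work-up releases the aldehyde, neither event touching the C=C bond, so the (Z)-geometry should be kept if the labile enal is used cold and at once.

Step 13
Reactants: 21 [(E)-7-iodohept-6-en-1-yl]triphenylphosphonium bromide; 24 (Z)-3-bromoprop-2-enal
Product: 26 (1Z,3Z,9E)-1-bromo-10-iododeca-1,3,9-triene, via phosphorus ylide 25 (not isolated)
Conditions: NaN(SiMe3)2 (1.0 equiv), THF, −78 to 0 °C; then 24, −78 to −20 °C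
Reagents that add atoms: none
Why: Wittig reaction of a non-stabilized ylide under lithium-free conditions at low temperature, which forms the (Z)-alkene through the kinetically favoured cis-oxaphosphetane, while the (Z)-bromoalkene of 24 and the (E)-iodoalkene are spectators.

Step 14
Reactants: 16 methyl 4-[(2R,5S)-5-ethynyloxolan-2-yl]butanoate; 26 (1Z,3Z,9E)-1-bromo-10-iododeca-1,3,9-triene
Product: 27 methyl 4-[(2R,5S)-5-[(3E,9Z,11Z)-12-bromododeca-3,9,11-trien-1-yn-1-yl]oxolan-2-yl]butanoate
Conditions: Pd(PPh3)4 (cat.), CuI (cat.), i-Pr2NH, THF (degassed), 0 °C to rt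
Reagents that add atoms: none
Why: Sonogashira coupling, in which oxidative addition of zerovalent palladium to the alkenyl C–I bond is much faster than to the alkenyl C–Br bond, so near 0 °C the alkyne should be coupled at the iodide only, with retention of the (E)-geometry and without touching ester, propargylic ether or (Z,Z)-bromodiene.

**Compound list**
1 | (R)-4-benzyloxazolidin-2-one | O=C1OC[C@@H](Cc2ccccc2)N1 | starting material
2 | 1,4-dioxane-2,6-dione (diglycolic anhydride) | O=C1COCC(=O)O1 | starting material
3 | lithium (R)-4-benzyl-2-oxooxazolidin-3-ide | [Li+].O=C1OC[C@@H](Cc2ccccc2)[N-]1 | intermediate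
4 | 2-{2-[(R)-4-benzyl-2-oxooxazolidin-3-yl]-2-oxoethoxy}acetic acid | OC(=O)COCC(=O)N1[C@H](Cc2ccccc2)COC1=O | intermediate
5 | 2-{2-[(R)-4-benzyl-2-oxooxazolidin-3-yl]-2-oxoethoxy}acetic 2,2-dimethylpropanoic anhydride | CC(C)(C)C(=O)OC(=O)COCC(=O)N1[C@H](Cc2ccccc2)COC1=O | intermediate
6 | (4R,4'R)-3,3'-(2,2'-oxydiacetyl)bis(4-benzyloxazolidin-2-one) | O=C(COCC(=O)N1[C@H](Cc2ccccc2)COC1=O)N1[C@H](Cc2ccccc2)COC1=O | intermediate
7 | ethane-1,2-diyl bis(trifluoromethanesulfonate) | O=S(=O)(OCCOS(=O)(=O)C(F)(F)F)C(F)(F)F | starting material
8 | disodium (1Z,1'Z)-2,2'-oxybis{1-[(R)-4-benzyl-2-oxooxazolidin-3-yl]ethen-1-olate} | [Na+].[Na+].[O-]/C(=C\O/C=C(\[O-])N1[C@H](Cc2ccccc2)COC1=O)N1[C@H](Cc2ccccc2)COC1=O | intermediate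
9 | sodium (Z)-1-[(R)-4-benzyl-2-oxooxazolidin-3-yl]-2-{[(S)-1-[(R)-4-benzyl-2-oxooxazolidin-3-yl]-1-oxo-4-[(trifluoromethylsulfonyl)oxy]butan-2-yl]oxy}ethen-1-olate | [Na+].[O-]/C(=C\O[C@@H](CCOS(=O)(=O)C(F)(F)F)C(=O)N1[C@H](Cc2ccccc2)COC1=O)N1[C@H](Cc2ccccc2)COC1=O | intermediate
10 | (4R,4'R)-3,3'-[(2S,5S)-oxolane-2,5-dicarbonyl]bis(4-benzyloxazolidin-2-one) | O=C([C@@H]1CC[C@@H](C(=O)N2[C@H](Cc3ccccc3)COC2=O)O1)N1[C@H](Cc2ccccc2)COC1=O | intermediate
11 | [(2S,5S)-oxolane-2,5-diyl]dimethanol | OC[C@@H]1CC[C@@H](CO)O1 | intermediate
12 | [(2S,5S)-5-(iodomethyl)oxolan-2-yl]methanol | IC[C@@H]1CC[C@@H](CO)O1 | intermediate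
13 | methyl acrylate | C=CC(=O)OC | starting material
14 | methyl 4-[(2R,5S)-5-(hydroxymethyl)oxolan-2-yl]butanoate | COC(=O)CCC[C@@H]1CC[C@@H](CO)O1 | intermediate
15 | methyl 4-[(2R,5S)-5-formyloxolan-2-yl]butanoate | COC(=O)CCC[C@@H]1CC[C@@H](C=O)O1 | intermediate
16 | methyl 4-[(2R,5S)-5-ethynyloxolan-2-yl]butanoate | COC(=O)CCC[C@@H]1CC[C@@H](C#C)O1 | intermediate
17 | hept-6-yn-1-ol | OCCCCCC#C | starting material
18 | 7-bromohept-1-yne | BrCCCCCC#C | intermediate
19 | [(E)-7-bromohept-1-en-1-yl]chlorobis(cyclopentadienyl)zirconium (cyclopentadienyl rings drawn σ-bound) | Cl[Zr](/C=C/CCCCCBr)(C1C=CC=C1)C1C=CC=C1 | intermediate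
20 | (E)-7-bromo-1-iodohept-1-ene | BrCCCCC/C=C/I | intermediate
21 | [(E)-7-iodohept-6-en-1-yl]triphenylphosphonium bromide | [Br-].I/C=C/CCCCC[P+](c1ccccc1)(c1ccccc1)c1ccccc1 | intermediate
22 | ethyl (Z)-3-bromoprop-2-enoate | CCOC(=O)/C=C\Br | starting material
23 | {[(Z)-3-bromo-1-ethoxyprop-2-en-1-yl]oxy}bis(2-methylpropyl)alumane | CCOC(O[Al](CC(C)C)CC(C)C)/C=C\Br | intermediate
24 | (Z)-3-bromoprop-2-enal | O=C/C=C\Br | intermediate
25 | [(E)-7-iodohept-6-en-1-ylidene]triphenylphosphorane | I/C=C/CCCCC=P(c1ccccc1)(c1ccccc1)c1ccccc1 | intermediate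
26 | (1Z,3Z,9E)-1-bromo-10-iododeca-1,3,9-triene | I/C=C/CCCC/C=C\C=C/Br | intermediate
27 | methyl 4-[(2R,5S)-5-[(3E,9Z,11Z)-12-bromododeca-3,9,11-trien-1-yn-1-yl]oxolan-2-yl]butanoate | COC(=O)CCC[C@@H]1CC[C@@H](C#C/C=C/CCCC/C=C\C=C/Br)O1 | target

Total step count: 14. Longest linear sequence: 9 steps (steps 1 to 8, then step 14).

**Steps most likely to fail**

Step 3 (proposed new method). What may go wrong:
- the sodium glycolate enolates may decompose before they attack the inductively deactivated bis-triflate;
- the electrophile may be lost by O-alkylation or elimination;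
- chains may grow by intermolecular alkylation;
- facial control in the ring-closing alkylation may erode.

Fallback with known chemistry, closing the ring at oxygen instead of at carbon. It gives up compounds 1 to 12 and needs, of the numbered compounds, only methyl acrylate 13. It sets out from commercial (S)-2-[(benzyloxy)methyl]oxirane F1 and comes back to the route at compound 14. Opening of F1 with allylmagnesium bromide (CuI cat., THF, −40 °C) should give (S)-1-(benzyloxy)hex-5-en-2-ol F2 with the carbinol centre untouched. Mukaiyama aerobic oxidative cyclization of F2 should close the oxolane 5-exo; the conditions are catalytic bis(1-morpholinocarbamoyl-4,4-dimethylpentane-1,3-dionato)cobalt (a divalent cobalt complex), O2, t-BuOOH, i-PrOH, 55 °C. This reaction type is known to favour 2,5-trans products, here [(2S,5S)-5-[(benzyloxy)methyl]oxolan-2-yl]methanol F3. Appel iodination (PPh3, I2, imidazole) should give (2S,5S)-2-[(benzyloxy)methyl]-5-(iodomethyl)oxolane F4. Giese addition to 13 (Bu3SnH, AIBN, benzene, 80 °C) should give methyl 4-[(2R,5S)-5-[(benzyloxy)methyl]oxolan-2-yl]butanoate F5, and hydrogenolysis (H2, Pd/C, EtOAc) compound 14. This line also avoids the statistical mono-iodination of step 5.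

Step 13. What may go wrong: Z-to-E isomerization or halide exchange of the labile bromo-enal during partial reduction, work-up or contact with the ylide solution, and incomplete Z-selectivity of the olefination.

The fallback sets out from phosphonium salt 21 (through ylide 25) and comes back at compound 26; step 12 is then not needed. Wittig reaction of 25 with commercial 3-(trimethylsilyl)prop-2-ynal, an aldehyde without a labile double bond (NaN(SiMe3)2, THF, −78 °C), should give [(3Z,9E)-10-iododeca-3,9-dien-1-yn-1-yl]trimethylsilane F6. Bromodesilylation (N-bromosuccinimide, AgNO3 cat., acetone) should give (3Z,9E)-1-bromo-10-iododeca-3,9-dien-1-yne F7. Syn-hydroboration of the bromoalkyne with dicyclohexylborane, followed by protonolysis of the C–B bond with acetic acid (retention), should deliver the (Z)-bromoalkene and thus 26.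

Step 14. What may go wrong: competing oxidative addition at the bromodiene C–Br bond (over-coupling or scrambling of the diene geometry) and oxidative homocoupling of the alkyne.

The fallback changes the order of bond construction so that no alkenyl bromide is present during the palladium step. It sets out from alkyne 16 (with 20 and 24 from the route) and comes back at target 27. Sonogashira coupling of 16 with (E)-7-bromo-1-iodohept-1-ene 20 (Pd(PPh3)4, CuI, i-Pr2NH) should give methyl 4-[(2R,5S)-5-[(E)-9-bromonon-3-en-1-yn-1-yl]oxolan-2-yl]butanoate F8. Quaternization with PPh3 (MeCN, 80 °C) should give {(E)-9-[(2S,5R)-5-(4-methoxy-4-oxobutyl)oxolan-2-yl]non-6-en-8-yn-1-yl}triphenylphosphonium bromide F9. Ylide formation (NaN(SiMe3)2, 1 equiv, THF, −78 °C) and Z-selective Wittig reaction with (Z)-3-bromoprop-2-enal 24 should give 27.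

**Further compounds**
F1 | step 3 | (S)-2-[(benzyloxy)methyl]oxirane | C(OCc1ccccc1)[C@@H]1CO1
F2 | step 3 | (S)-1-(benzyloxy)hex-5-en-2-ol | C=CCC[C@H](O)COCc1ccccc1
F3 | step 3 | [(2S,5S)-5-[(benzyloxy)methyl]oxolan-2-yl]methanol | OC[C@@H]1CC[C@@H](COCc2ccccc2)O1
F4 | step 3 | (2S,5S)-2-[(benzyloxy)methyl]-5-(iodomethyl)oxolane | IC[C@@H]1CC[C@@H](COCc2ccccc2)O1
F5 | step 3 | methyl 4-[(2R,5S)-5-[(benzyloxy)methyl]oxolan-2-yl]butanoate | COC(=O)CCC[C@@H]1CC[C@@H](COCc2ccccc2)O1
F6 | step 13 | [(3Z,9E)-10-iododeca-3,9-dien-1-yn-1-yl]trimethylsilane | C[Si](C)(C)C#C/C=C\CCCC/C=C/I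
F7 | step 13 | (3Z,9E)-1-bromo-10-iododeca-3,9-dien-1-yne | BrC#C/C=C\CCCC/C=C/I
F8 | step 14 | methyl 4-[(2R,5S)-5-[(E)-9-bromonon-3-en-1-yn-1-yl]oxolan-2-yl]butanoate | COC(=O)CCC[C@@H]1CC[C@@H](C#C/C=C/CCCCCBr)O1
F9 | step 14 | {(E)-9-[(2S,5R)-5-(4-methoxy-4-oxobutyl)oxolan-2-yl]non-6-en-8-yn-1-yl}triphenylphosphonium bromide | [Br-].COC(=O)CCC[C@@H]1CC[C@@H](C#C/C=C/CCCCC[P+](c2ccccc2)(c2ccccc2)c2ccccc2)O1
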